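The data are calculated for an exercise, noise included.

- By the first reading, 10.0 s into dawn, the links Z stand at 72.8 %, and at 120 s they stand at 72.2 %. Autumn also ends below its first reading, so in both runs Z stands within seconds about where it ends.

| setting | dawn | autumn | north-west | east |
|---|---|---|---|---|
| D | 0.0034 M | 0.0075 M | 0.0050 M | 0.0050 M |
| X | 5.1 mM | 5.1 mM | 5.10 mM | 5.10 mM |
| L | 1 mM | 1 mM | 1.00 mM | 1.00 mM |
| temperature | 8 °C | 24 °C |  |  |
| remark | run made earlier | run made earlier | at 0 °C until 40 s, from then on at 30 °C | at 30 °C throughout |
| time |  |  | 3.0 min | 3.0 min |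

| run | time / s | Z / % |
|---|---|---|
| dawn | 10.0 | 72.8 |
| dawn | 15.0 | 74.1 |
| dawn | 30.0 | 73.5 |
| dawn | 50.0 | 72.9 |
| dawn | 60.0 | 73.5 |
| dawn | 80.0 | 72.4 |
| dawn | 120 | 72.2 |
| autumn | 10.0 | 59.5 |
| autumn | 15.0 | 58.5 |
| autumn | 20.0 | 58.5 |
| autumn | 25.0 | 58.2 |
| autumn | 30.0 | 57.6 |
| autumn | 40.0 | 57.9 |

(standard deviation of a reading: 0.3 percentage points)

* which of the two ends with the higher amount of Z, in percent of the D charged ("neither" if they lie within 2 percentage points) (north-west / east / neither)
* Z at the end, in percent of the D charged, north-west
* Z at the end, in percent of the D charged, east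



- Averaged over each run, Z is 73.1 % in dawn and 58.4 % in autumn. Dawn charges more X than D, yet D is missing from Z, so I suppose that D has another way out than X.
- I call the toll the D missing from Z per D found in Z, divided by charged [D] over charged [X]. It reads 0.553 in dawn and 0.485 in autumn. A straight line in temperature through these two gives 0.587 at 0 °C and 0.459 at 30 °C, and this toll of the race for D between X and the other way out, taken at the warm temperature, is what I carry.
- North-west and east look like twins: they have the same charges and share 30 °C for the last 140 s. They differ in the first 40 s. Dawn's Z stands near its end value within a quarter of that span, so I take north-west's race as run cold and its warming as coming too late, which is kinetic control, not thermodynamic control.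
- My reckoning therefore gives north-west 63.5 % and east 68.9 %. East is higher by 5.4 percentage points, more than the margin.
- The forecast differs. It says neither, with 71 % for north-west (65 % to 77 %) and 71 % for east (65 % to 77 %), holding of north-west that “Its cold start should therefore be forgotten”.
- East ends at 67.8 % and north-west at 60.8 %, so the higher one is east.

    D + X ⇌ Z + G (K = 98.5, k = 62.9 M⁻¹ s⁻¹, Ea = 48.0 kJ mol⁻¹, ΔH = 35.0 kJ mol⁻¹)
    2 D → E (k = 23.2 M⁻¹ s⁻¹, Ea = 35.0 kJ mol⁻¹)
    D + L → J (k = 30.4 M⁻¹ s⁻¹, Ea = 39.0 kJ mol⁻¹)
    (constants at 0 °C)

- In east the exchange of D + X with Z + G has a relaxation half-life of 0.784 s, short against the 3.0 min. E, in percent of the D charged, stands in north-west at 28.4 % at 0.667 min and at 28.5 % at 3.00 min, against 20.3 % in east at that time. East's end reads a toll of 0.484 beside the carried 0.459. The neighbour of east charged with 0.0040 M of L ends with Z at 52.9 %, so its toll is 0.907, twice the carried 0.459.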